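Locants follow coumarin numbering throughout: unprimed for the 7-methoxycoumarin half (benzene ring A), primed for the 5,7-dihydroxycoumarin half (benzene ring B). Compound numbers are those of the list after the steps.

## The problem

The target 15, 5,7-dihydroxy-8-[(7-methoxy-2-oxo-2H-chromen-8-yl)oxy]-2H-chromen-2-one, is two coumarins joined only through one oxygen atom, which links C8 of the ring A half to C8' of the ring B half. That oxygen is the centre of a tetra-ortho-substituted diaryl ether: C8 lies between C7 (OMe) and C8a (O1), and C8' between C7' (OH) and C8a' (O1'). There is no stereocentre, so nothing has to be set and no centre can steer another. All selectivity is positional: which of the three contiguous oxygens of ring A (on C7, C8, C8a) and the four of ring B (on C5', C7', C8', C8a') becomes methyl ether, free phenol, bridge or lactone oxygen. The choice of reagents is limited by four things: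
- the two lactones, which hydroxide and alkoxide open;
- the C3=C4 and C3'=C4' double bonds, which hydrogenolysis saturates;
- the single aryl methyl ether, which must outlive the unmasking of the two ring B phenols;
- ring B itself, a 1,2,3,5-tetraoxygenated benzene that oxidises easily once its phenols are free.

The feature that opens the route is that in each half the lactone oxygen (O1, O1') joins the carbonyl carbon (C2, C2') to the aryl carbon (C8a, C8a') ortho to the ether-bearing carbon (C8, C8'). This is the connectivity left when an oxygen atom is inserted into the aryl–carbonyl bond of a 7-aryloxyindan-1-one, and in such an indanone the carbonyl stands ortho to the carbon that must be etherified, where it can activate a nucleophilic aromatic substitution.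

## Retrosynthesis

**Cut 1, the benzyl ethers (15 ⇒ 14).** The last operation removes the protecting groups on O5' and O7', cutting two O–CH2 bonds of 14. Benzyl is preferred to methyl, which could not be told from the C7 methyl ether, and to acyl or silyl groups, which would not survive the carbonate base of the ether-forming step. The forward step must cleave aryl benzyl ethers with a boron trihalide and a cation scavenger at low temperature. Catalytic hydrogenolysis is excluded because it would also saturate C3=C4 and C3'=C4'.

**Cut 2, the two ring double bonds (14 ⇒ 13).** Removing C3=C4 and C3'=C4' leads to the bis(dihydrocoumarin) 13. Placing the unsaturation after the oxygen insertion keeps the key step on saturated ketones; the corresponding indenones would offer a peracid an epoxidisable enone and a competing vinyl migration. The forward step is a twofold dehydrogenation by a high-potential quinone, and both C4 and C4' are benzylic carbons ortho or para to oxygen donors, which favours hydride abstraction.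

**Cut 3, the lactone oxygens (13 ⇒ 10, key).** O1–C8a and O1'–C8a' are cut and C2–C8a and C2'–C8a' rejoined, a twofold retro-Baeyer–Villiger step that contracts both lactones to the indan-1-ones of 10 (forward, through the monolactones 11 and 12).
- The neighbouring cuts are lactonisation at O1–C2 and C–C annulation at C4–C4a. Both would require phenols that carry one more oxygen on each ring, with four different oxygen roles on ring B, and an ether forged between two unactivated, electron-rich rings.
- The chosen cut takes one oxygen off each ring and replaces it by a ketone that does two jobs: it activates the ortho carbon for ether formation and it marks where the oxygen will later go.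
- Both halves carry the same functional group, so one operation serves both.
- The forward reaction must give aryl rather than CH2 migration in each half and leave the electron-rich rings unoxidised.

**Cut 4, the diaryl ether (10 ⇒ 4 + 9).** The bond between the bridging oxygen and C7 of the ring A indanone is cut, giving the fluoro ketone 4 and the phenol 9.
- The polarity is dictated by the substituents. C7 of 4 has the ketone ortho and no donor para, whereas C7 of the ring B indanone is para to the C4 alkoxy group and cannot act as the electrophile; its phenoxide, however, is made nucleophilic by ortho and para alkoxy groups.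
- Fluoride is chosen as leaving group over a sulfonate ester, which phenoxides attack at sulfur, and over bromide with copper, which is kept as the fallback.
- The forward step must effect substitution at a fluoride flanked by OMe and the acyl-bearing carbon with a di-ortho-substituted phenoxide.

**Cut 5, the ring A indanone (4 ⇒ 3 ⇒ 2 ⇒ 1).** The C3–C3a bond is cut (Nazarov-type closure of the aryl vinyl ketone 3), then the oxidation level is adjusted (alcohol 2) and the C1–C2 bond cut (vinyl addition to aldehyde 1). Friedel–Crafts acylation of an arylpropanoic acid cannot place the carbonyl next to the C–F carbon. Bringing the carbonyl carbon in as the aldehyde of 1 fixes that position, and the ring then closes at the only free ortho carbon, which is para to OMe.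

**Cut 6, protecting-group exchange on ring B (9 ⇒ 8 ⇒ 7).** The two benzyl ethers of 9 are cut back to triol 8, and the three O–H bonds of 8 to the trimethyl ether 7. The ring closure that makes 7 needs strong acid, which methyl ethers survive and benzyl ethers do not, while methyl ethers on ring B could not be distinguished from the ring A methyl ether at the end. The exchange is therefore made at the indanone stage. The forward benzylation must leave the C7 hydroxyl free; that hydroxyl is hydrogen-bonded to the ketone, and it is the one needed as nucleophile in step 8.

**Cut 7, the ring B indanone (7 ⇒ 6 ⇒ 5).** The C1–C7a bond is cut (intramolecular Friedel–Crafts acylation of acid 6), and 6 comes from the cinnamic acid 5 by saturation. Here the acylation direction is sound: only one ortho position of 6 is free and it is ortho to a methoxy group, so a single indanone can form.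

## Roads not taken

**Alternative 1: Danheiser benzannulation for ring B.**
- *Cut:* two C–C bonds of ring B, C4a'–C8a' and C5'–C6'. This leaves a cyclobutenone that already carries the finished A-half coumarin on oxygen (A2) and a two-carbon silyl ynol ether (A3).
- *Key step:* heating A2 with A3 would open the four-membered ring to a vinylketene, add the alkyne across the ketene, open the new cyclobutenone and close the dienylketene in a 6π step, giving the phenol A1.
- *Merits:* the bridging oxygen is attached at an sp3 carbon of A2, by alkylation of the phenol A4, so the hindered aryl–O coupling of step 8 never arises. The outer oxygens of ring B also emerge differentiated: free OH on C8a' where the lactone must be built, silyl ethers on the C5' and C7' oxygens.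
- *Weak points:* A2 is the silyl enol ether of an α-aryloxycyclobutane-1,3-dione, strained, with an aryloxide leaving group next to the carbonyl and no comfortable preparation. The cascade needs roughly 80–150 °C, where A3 and the silyl enol ether of A2 are both at risk. A1 still lacks the whole pyranone of the B half, which must be annulated by C–C bond formation at C4a', between the free OH and a bulky silyloxy group, before desilylation.
- *Comparison:* Alternative 1 is better on how the ether is made and on oxygen differentiation. It is worse on precedent and on the steps left after its key step. The chosen plan sets against it purchased arene rings, reaction types known for their substrate class, and a key step that delivers both lactone rings at once with the oxygens placed by the ketones.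

**Alternative 2: Dieckmann-type cyclisation for ring A.**
- *Cut:* C8–C8a of ring A at the oxidation level of a cyclohexane-1,3-dione; the open-chain precursor is the keto ester A6.
- *Key step:* under a hindered alkoxide base the aryloxymethyl ketone enolate of A6 would attack the ester and close the six-membered carbocycle of A5.
- *Merits:* the ether is made by SN2 alkylation of a phenol with an α-halo ketone, which is easier than any aryl–O coupling and on this point better than step 8. The ring B partner is symmetrical (two equal acetal-protected oxygens flank the ether), so no regiochemical question arises on that ring.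
- *Weak points:* A5 is far from 15. Ring A must be aromatised to the aromatic diol in the presence of a benzyl ether. Its two equivalent hydroxyls must then be told apart by a statistical mono-methylation. Two pyranone rings must finally be annulated by separate C–C bond formations, one on each crowded, electron-rich ring.
- *Comparison:* none of those later steps has the positional certainty of oxygen insertion at a ketone, and the total would exceed the chosen route by several steps. The chosen plan has the harder ether formation and sets against it intact purchased arene rings, no aromatisation, no statistical step and no late C–C bond formation.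

**Alternative 3: biomimetic recyclisation of a pyranone to ring B.**
- *Cut:* C8'–C8a' of ring B in a masked polyketide chain, the 6-(aryloxymethyl)-4-benzyloxy-2-pyranone A8, itself made by alkylating A4.
- *Key step:* a magnesium alkoxide in an alcohol would open the pyranone at its lactone carbonyl; the enolate at the aryloxymethyl carbon would then attack the liberated ester carbonyl in a Claisen condensation that closes ring B as the aromatic diol A7.
- *Merits:* on paper this is the most economical of the four plans. The ether comes from an SN2 reaction. A7 already contains the complete A-half coumarin. Its two free hydroxyls are equivalent (either may become O1', the other is the C7' hydroxyl). Only one pyranone annulation and one debenzylation would remain. On the ether bond and on distance to the target it is better than the chosen plan.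
- *Weak points:* the weakness is the key step itself. The enolate needed is the less acidic one, since the methylene between the enol ether and the ketone is deprotonated first. The opened chain can close again on oxygen to return A8, the usual fate of 3,5-dioxo esters, while closure on carbon to the aromatic ring is the less favoured branch. The alkoxide also opens the A-half coumarin lactone while the cyclisation is awaited. The remaining annulation of the B-half pyranone onto a ring with two free phenols beside the hindered ether is a further unknown.
- *Comparison:* the chosen plan accepts a longer route and a harder ether formation. It sets against them a key step of a known reaction type whose regiochemistry is decided by the position of the ketones, not by a competition between enolates.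

Key step: step 9

Assumption: compounds 1 and 5 are taken as purchased; alcohol 2 is racemic and its stereocentre is removed in step 2.

## Route

Step 1
Reactants: 1 2-fluoro-3-methoxybenzaldehyde
Product: 2 1-(2-fluoro-3-methoxyphenyl)prop-2-en-1-ol (racemic)
Conditions: CH2=CHMgBr, THF, −78 → 0 °C; aq NH4Cl
Reagents that add atoms: vinylmagnesium bromide, C=C[Mg]Br
Why: 1,2-Addition of a vinyl Grignard reagent to an aryl aldehyde; at low temperature the ortho fluoride is not displaced, and the racemic carbinol centre is erased in step 2.

Step 2
Reactants: 2 1-(2-fluoro-3-methoxyphenyl)prop-2-en-1-ol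
Product: 3 1-(2-fluoro-3-methoxyphenyl)prop-2-en-1-one
Conditions: Dess–Martin periodinane, CH2Cl2, 0 °C → rt
Reagents that add atoms: none
Why: Dess–Martin oxidation of an allylic, benzylic alcohol under near-neutral conditions should give the aryl vinyl ketone, which is prone to polymerisation and is taken into step 3 without storage.

Step 3
Reactants: 3 1-(2-fluoro-3-methoxyphenyl)prop-2-en-1-one
Product: 4 7-fluoro-6-methoxyindan-1-one
Conditions: TfOH, ClCH2CH2Cl, 0 → 50 °C
Reagents that add atoms: none
Why: Nazarov-type 4π cyclisation of a protonated aryl vinyl ketone in superacid is an established route to indan-1-ones; one carbon ortho to the acyl group is blocked by fluorine and the other is para to OMe, so only the 7-fluoro-6-methoxy isomer can form.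

Step 4
Reactants: 5 (E)-3-(2,4,5-trimethoxyphenyl)prop-2-enoic acid
Product: 6 3-(2,4,5-trimethoxyphenyl)propanoic acid
Conditions: H2 (1 atm), Pd/C, EtOAc–MeOH, rt
Reagents that add atoms: none
Why: Catalytic hydrogenation of a cinnamic acid double bond; the aryl methyl ethers and the acid are inert.

Step 5
Reactants: 6 3-(2,4,5-trimethoxyphenyl)propanoic acid
Product: 7 4,6,7-trimethoxyindan-1-one
Conditions: P2O5–MeSO3H (Eaton's reagent), 50 °C
Reagents that add atoms: none
Why: Intramolecular Friedel–Crafts acylation; the only free ortho carbon is ortho to a methoxy group, the situation of the well-known closure to 4,7-dimethoxyindan-1-one, and any loss of the C7 methyl group is harmless because step 6 removes all three.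

Step 6
Reactants: 7 4,6,7-trimethoxyindan-1-one
Product: 8 4,6,7-trihydroxyindan-1-one
Conditions: BBr3, CH2Cl2, −78 °C → rt; then H2O
Reagents that add atoms: none
Why: BBr3 cleavage of aryl methyl ethers (boron–oxygen complexation, then bromide attack at methyl) tolerates the ketone; the hydroxyquinol-type triol is handled under argon and benzylated without delay.

Step 7
Reactants: 8 4,6,7-trihydroxyindan-1-one
Product: 9 4,6-bis(benzyloxy)-7-hydroxyindan-1-one
Conditions: BnBr (2.1 equiv), K2CO3, acetone, 40 °C, Ar
Reagents that add atoms: benzyl bromide, BrCc1ccccc1
Why: Williamson etherification; the C7 hydroxyl is hydrogen-bonded to the C1 carbonyl and is the slowest to alkylate with a carbonate base, the selectivity known from 2,3,4-trihydroxy- and 2,5-dihydroxyacetophenones, which keep the chelated hydroxyl free.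

Step 8
Reactants: 4 7-fluoro-6-methoxyindan-1-one; 9 4,6-bis(benzyloxy)-7-hydroxyindan-1-one
Product: 10 4,6-bis(benzyloxy)-7-[(6-methoxy-1-oxoindan-7-yl)oxy]indan-1-one
Conditions: Cs2CO3, DMSO, 100 °C, Ar
Reagents that add atoms: none
Why: Nucleophilic aromatic substitution by addition–elimination: the fluoride of 4 is ortho to a ketone that the five-membered ring holds coplanar with the arene, so the Meisenheimer charge is delocalised onto the carbonyl oxygen, and the phenoxide of 9 is made electron-rich by its ortho and para benzyloxy groups. Ketone-activated displacement of fluoride from 7-fluoroindan-1-ones by phenoxides is a known reaction type.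

Step 9
Reactants: 10 4,6-bis(benzyloxy)-7-[(6-methoxy-1-oxoindan-7-yl)oxy]indan-1-one
Product: 13 8-{[5,7-bis(benzyloxy)-2-oxochroman-8-yl]oxy}-7-methoxychroman-2-one, via ring A monolactone 11 (not isolated), via ring B monolactone 12 (not isolated)
Conditions: mCPBA (5 equiv), NaHCO3, CH2Cl2, 0 °C → rt, dark
Reagents that add atoms: m-chloroperbenzoic acid (mCPBA), OOC(=O)c1cccc(Cl)c1
Why: Baeyer–Villiger oxidation, the reaction type known to turn indan-1-ones into 3,4-dihydrocoumarins, is applied here to two ketones in one molecule. The peracid adds to each ketone carbonyl to give a Criegee tetrahedral adduct, and the aryl carbon C7a then shifts from carbon to the proximal peroxide oxygen as 3-chlorobenzoate leaves; this makes O1–C8a and O1–C2 in the A half and O1'–C8a' and O1'–C2' in the B half. Each six-membered lactone therefore arises by one-atom ring expansion of a cyclopentanone (insertion into the C1–C7a bond), not by cyclisation of an open chain, so no ring-closure geometry has to be met. Whichever ketone reacts first, the monolactones 11 and 12 keep an unchanged second indanone and converge on 13. No stereocentre is formed. The step needs aryl rather than CH2 migration in both halves: an sp2 aryl carbon migrates better than a primary alkyl carbon, and each migrating carbon carries an ortho aryloxy oxygen that stabilises the positive charge building up in the transition state. It also needs the peracid to spare the electron-rich rings: the bicarbonate buffer removes the acid that would catalyse arene hydroxylation, and the ring B phenols are capped as benzyl ethers so that no free, quinone-forming phenol is exposed.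

Step 10
Reactants: 13 8-{[5,7-bis(benzyloxy)-2-oxochroman-8-yl]oxy}-7-methoxychroman-2-one
Product: 14 5,7-bis(benzyloxy)-8-[(7-methoxy-2-oxo-2H-chromen-8-yl)oxy]-2H-chromen-2-one
Conditions: DDQ (3 equiv), 1,4-dioxane, 100 °C
Reagents that add atoms: none
Why: DDQ dehydrogenation of 3,4-dihydrocoumarins proceeds by hydride abstraction from C4 and C4' followed by loss of the C3 proton; C4 is para to the C7 methoxy group and C4' is ortho and para to the two benzyloxy groups, which stabilises both benzylic cations.

Step 11
Reactants: 14 5,7-bis(benzyloxy)-8-[(7-methoxy-2-oxo-2H-chromen-8-yl)oxy]-2H-chromen-2-one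
Product: 15 5,7-dihydroxy-8-[(7-methoxy-2-oxo-2H-chromen-8-yl)oxy]-2H-chromen-2-one
Conditions: BCl3, C6HMe5, CH2Cl2, −78 °C; then MeOH
Reagents that add atoms: none
Why: Lewis-acid debenzylation with pentamethylbenzene as a non-coordinating benzyl-cation scavenger cleaves aryl benzyl ethers at low temperature and should leave the aryl methyl ether, both lactones and the C3=C4 and C3'=C4' bonds untouched.

## Compound list

1 | 2-fluoro-3-methoxybenzaldehyde | COc1cccc(C=O)c1F | starting material
2 | 1-(2-fluoro-3-methoxyphenyl)prop-2-en-1-ol (racemic) | COc1cccc(C(O)C=C)c1F | intermediate
3 | 1-(2-fluoro-3-methoxyphenyl)prop-2-en-1-one | COc1cccc(C(=O)C=C)c1F | intermediate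
4 | 7-fluoro-6-methoxyindan-1-one | COc1ccc2CCC(=O)c2c1F | intermediate
5 | (E)-3-(2,4,5-trimethoxyphenyl)prop-2-enoic acid | COc1cc(OC)c(/C=C/C(=O)O)cc1OC | starting material
6 | 3-(2,4,5-trimethoxyphenyl)propanoic acid | COc1cc(OC)c(CCC(=O)O)cc1OC | intermediate
7 | 4,6,7-trimethoxyindan-1-one | COc1cc(OC)c2CCC(=O)c2c1OC | intermediate
8 | 4,6,7-trihydroxyindan-1-one | Oc1cc(O)c2CCC(=O)c2c1O | intermediate
9 | 4,6-bis(benzyloxy)-7-hydroxyindan-1-one | Oc1c(OCc2ccccc2)cc(OCc2ccccc2)c2CCC(=O)c12 | intermediate
10 | 4,6-bis(benzyloxy)-7-[(6-methoxy-1-oxoindan-7-yl)oxy]indan-1-one | COc1ccc2CCC(=O)c2c1Oc1c(OCc2ccccc2)cc(OCc2ccccc2)c2CCC(=O)c12 | intermediate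
11 | 4,6-bis(benzyloxy)-7-[(7-methoxy-2-oxochroman-8-yl)oxy]indan-1-one (ring A monolactone) | COc1ccc2CCC(=O)Oc2c1Oc1c(OCc2ccccc2)cc(OCc2ccccc2)c2CCC(=O)c12 | intermediate
12 | 5,7-bis(benzyloxy)-8-[(6-methoxy-1-oxoindan-7-yl)oxy]chroman-2-one (ring B monolactone) | COc1ccc2CCC(=O)c2c1Oc1c(OCc2ccccc2)cc(OCc2ccccc2)c2CCC(=O)Oc12 | intermediate
13 | 8-{[5,7-bis(benzyloxy)-2-oxochroman-8-yl]oxy}-7-methoxychroman-2-one | COc1ccc2CCC(=O)Oc2c1Oc1c(OCc2ccccc2)cc(OCc2ccccc2)c2CCC(=O)Oc12 | intermediate
14 | 5,7-bis(benzyloxy)-8-[(7-methoxy-2-oxo-2H-chromen-8-yl)oxy]-2H-chromen-2-one | COc1ccc2ccc(=O)oc2c1Oc1c(OCc2ccccc2)cc(OCc2ccccc2)c2ccc(=O)oc12 | intermediate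
15 | 5,7-dihydroxy-8-[(7-methoxy-2-oxo-2H-chromen-8-yl)oxy]-2H-chromen-2-one | COc1ccc2ccc(=O)oc2c1Oc1c(O)cc(O)c2ccc(=O)oc12 | target

## Step count and least certain steps

Total: 11 steps. Longest linear sequence: 8 steps (5 → 15, steps 4–11). The ring A fragment 4 takes 3 steps (1 → 4) and joins at step 8.

**Step 9 (key step).** The most likely failure is slow addition of the peracid to two hindered, aryl-conjugated ketones. The reaction would then have to be forced with acid catalysis, and under those conditions electrophilic oxidation of the trioxygenated ring B and of the benzyl ether methylenes could overtake the ring expansion. Migration of CH2 instead of aryl is the lesser concern. Fallback: exchange the ring B benzyl ethers for electron-withdrawing acetates before the oxidation, so that a stronger, buffered peracid can be used. Setting out from 10, hydrogenolysis (H2, Pd/C, EtOAc) would give 4,6-dihydroxy-7-[(6-methoxy-1-oxoindan-7-yl)oxy]indan-1-one F1, and acetylation (Ac2O, pyridine) the diacetate F2. Baeyer–Villiger oxidation with CF3CO3H (from (CF3CO)2O and urea–H2O2, Na2HPO4, CH2Cl2) would then give the bis(dihydrocoumarin) diacetate F3, and DDQ in dioxane the bis(coumarin) diacetate F4. The acetates cannot be removed before this dehydrogenation, because the dihydrocoumarin lactones are aryl esters of like reactivity. Mild methanolysis of F4 (K2CO3, MeOH, then dilute HCl to reclose any opened coumarin) returns to the route at 15.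

**Step 8.** The most likely failure is slow substitution at the congested, only ketone-activated fluoride. At the temperature then required, base-mediated aldol self-condensation of the two indanones and air oxidation of the electron-rich phenoxide would consume material. Fallback: a copper-catalysed Ullmann coupling in place of the substitution. Commercial 2-bromo-3-methoxybenzaldehyde would be taken through the operations of steps 1–3 to 1-(2-bromo-3-methoxyphenyl)prop-2-en-1-ol F5, 1-(2-bromo-3-methoxyphenyl)prop-2-en-1-one F6 and 7-bromo-6-methoxyindan-1-one F7. F7 and 9 with CuI, picolinic acid and K3PO4 in DMSO at 90 °C should give 10, the ortho carbonyl group assisting the copper insertion. The fallback sets out from 9 and returns at 10.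

**Step 7.** The most likely failure is loss of site selectivity: alkylation of the chelated C7 hydroxyl, or incomplete alkylation at the C6 hydroxyl beside it. Autoxidation of the triol under basic conditions is a second risk. Fallback: from 8, exhaustive benzylation (excess BnBr, K2CO3, DMF) to 4,6,7-tris(benzyloxy)indan-1-one F8. The one benzyl group next to the carbonyl is then removed under chelation control with MgBr2·OEt2 in toluene–Et2O at reflux, returning at 9.

**Step 10.** The most likely failure is incomplete dehydrogenation of the second lactone ring, with slow oxidative attack of the quinone on the benzyl ether methylenes during prolonged heating. Fallback: from 13, twofold α-selenenylation of the lactone enolates (LiN(SiMe3)2, THF, −78 °C; PhSeCl) to 5,7-bis(benzyloxy)-8-{[7-methoxy-2-oxo-3-(phenylselanyl)chroman-8-yl]oxy}-3-(phenylselanyl)chroman-2-one F9. Oxidation with H2O2 gives the bis(selenoxide) F10, which undergoes spontaneous syn-elimination, returning at 14.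

## Further compounds

F1 | step 9 | 4,6-dihydroxy-7-[(6-methoxy-1-oxoindan-7-yl)oxy]indan-1-one | COc1ccc2CCC(=O)c2c1Oc1c(O)cc(O)c2CCC(=O)c12
F2 | step 9 | 7-[(6-methoxy-1-oxoindan-7-yl)oxy]-1-oxoindane-4,6-diyl diacetate | COc1ccc2CCC(=O)c2c1Oc1c(OC(C)=O)cc(OC(C)=O)c2CCC(=O)c12
F3 | step 9 | 8-[(7-methoxy-2-oxochroman-8-yl)oxy]-2-oxochromane-5,7-diyl diacetate | COc1ccc2CCC(=O)Oc2c1Oc1c(OC(C)=O)cc(OC(C)=O)c2CCC(=O)Oc12
F4 | step 9 | 8-[(7-methoxy-2-oxo-2H-chromen-8-yl)oxy]-2-oxo-2H-chromene-5,7-diyl diacetate | COc1ccc2ccc(=O)oc2c1Oc1c(OC(C)=O)cc(OC(C)=O)c2ccc(=O)oc12
F5 | step 8 | 1-(2-bromo-3-methoxyphenyl)prop-2-en-1-ol (racemic) | COc1cccc(C(O)C=C)c1Br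
F6 | step 8 | 1-(2-bromo-3-methoxyphenyl)prop-2-en-1-one | COc1cccc(C(=O)C=C)c1Br
F7 | step 8 | 7-bromo-6-methoxyindan-1-one | COc1ccc2CCC(=O)c2c1Br
F8 | step 7 | 4,6,7-tris(benzyloxy)indan-1-one | O=C1CCc2c(OCc3ccccc3)cc(OCc3ccccc3)c(OCc3ccccc3)c12
F9 | step 10 | 5,7-bis(benzyloxy)-8-{[7-methoxy-2-oxo-3-(phenylselanyl)chroman-8-yl]oxy}-3-(phenylselanyl)chroman-2-one (mixture of diastereomers) | COc1ccc2CC([Se]c3ccccc3)C(=O)Oc2c1Oc1c(OCc2ccccc2)cc(OCc2ccccc2)c2CC([Se]c3ccccc3)C(=O)Oc12
F10 | step 10 | 5,7-bis(benzyloxy)-8-{[7-methoxy-2-oxo-3-(phenylseleninyl)chroman-8-yl]oxy}-3-(phenylseleninyl)chroman-2-one (mixture of stereoisomers) | COc1ccc2CC([Se](=O)c3ccccc3)C(=O)Oc2c1Oc1c(OCc2ccccc2)cc(OCc2ccccc2)c2CC([Se](=O)c3ccccc3)C(=O)Oc12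
A1 | alternative 1 | 8-{2-hydroxy-4,6-bis[(triisopropylsilyl)oxy]phenoxy}-7-methoxy-2H-chromen-2-one | COc1ccc2ccc(=O)oc2c1Oc1c(O)cc(O[Si](C(C)C)(C(C)C)C(C)C)cc1O[Si](C(C)C)(C(C)C)C(C)C
A2 | alternative 1 | 7-methoxy-8-({4-oxo-2-[(triisopropylsilyl)oxy]cyclobut-2-en-1-yl}oxy)-2H-chromen-2-one (racemic) | COc1ccc2ccc(=O)oc2c1OC1C(=O)C=C1O[Si](C(C)C)(C(C)C)C(C)C
A3 | alternative 1 | (ethynyloxy)triisopropylsilane | C#CO[Si](C(C)C)(C(C)C)C(C)C
A4 | alternative 1 | 8-hydroxy-7-methoxy-2H-chromen-2-one | COc1ccc2ccc(=O)oc2c1O
A5 | alternative 2 | 2-[4-(benzyloxy)-2,6-bis(methoxymethoxy)phenoxy]cyclohexane-1,3-dione | O=C1CCCC(=O)C1Oc1c(OCOC)cc(OCc2ccccc2)cc1OCOC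
A6 | alternative 2 | methyl 6-[4-(benzyloxy)-2,6-bis(methoxymethoxy)phenoxy]-5-oxohexanoate | COC(=O)CCCC(=O)COc1c(OCOC)cc(OCc2ccccc2)cc1OCOC
A7 | alternative 3 | 8-[4-(benzyloxy)-2,6-dihydroxyphenoxy]-7-methoxy-2H-chromen-2-one | COc1ccc2ccc(=O)oc2c1Oc1c(O)cc(OCc2ccccc2)cc1O
A8 | alternative 3 | 8-{[4-(benzyloxy)-6-oxo-6H-pyran-2-yl]methoxy}-7-methoxy-2H-chromen-2-one | COc1ccc2ccc(=O)oc2c1OCc1cc(OCc2ccccc2)cc(=O)o1
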